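**Strategy.** The route brings the benzylic carbon C2 of the 1,4-benzodioxane ring in as a CH2 group and forges its O1–C2 bond by oxidative C–H etherification. The structure invites this: C2 sits para to the guaiacyl oxygen, so hydride abstraction gives a quinone-methide-type cation that the neighbouring catechol phenol captures. One operation closes the dioxane ring and sets C2 trans to C3, the only benzodioxane stereocentre that is bought (from a glycidyl ether). The precursor is an acyclic aryl ether of a 1-aryl-3-benzyloxypropan-2-ol with a single stereocentre. The remote flavanone C2 centre is set separately by catalyst-controlled conjugate arylation of a chromone.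

Key step: step 4

Assumption 1: the (S)-configured biaryl bisphosphine in step 7 is taken to deliver the (2S)-flavanone, by analogy with the sense of aryl transfer to cyclic enones; this is to be confirmed on a model arylation of 15, and the antipodal ligand is to be used if the sense is opposite.
Assumption 2: compounds 1, 2, 5 and 14 are taken as commercially available.

Step 1
Reactants: 1 1-(benzyloxy)-4-bromo-2-methoxybenzene; 2 (R)-benzyl glycidyl ether [(2R)-2-[(benzyloxy)methyl]oxirane]
Product: 4 (2R)-1-[4-(benzyloxy)-3-methoxyphenyl]-3-(benzyloxy)propan-2-ol, via [4-(benzyloxy)-3-methoxyphenyl]magnesium bromide 3 (not isolated)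
Conditions: Mg, THF, reflux (I2 initiation); then CuI (10 mol %), 2, THF, −30 °C to 0 °C; aq. NH4Cl
Reagents that add atoms: none
Why: Grignard formation followed by Cu-catalysed SN2 ring-opening of the terminal epoxide at its unsubstituted CH2 should give the homobenzylic alcohol, the stereocentre of 2 being carried over untouched as the (R)-carbinol.

Step 2
Reactants: 4 (2R)-1-[4-(benzyloxy)-3-methoxyphenyl]-3-(benzyloxy)propan-2-ol; 5 4-bromo-2-hydroxybenzaldehyde
Product: 6 4-bromo-2-({(2S)-1-[4-(benzyloxy)-3-methoxyphenyl]-3-(benzyloxy)propan-2-yl}oxy)benzaldehyde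
Conditions: PPh3, DIAD, toluene/THF, 0 °C to rt
Reagents that add atoms: none
Why: Mitsunobu etherification with the acidic salicylaldehyde phenol should proceed by SN2 inversion, turning the (R)-carbinol into the (S)-aryl ether and placing this oxygen meta to bromine, which fixes the regiochemistry of the later dioxane ring.

Step 3
Reactants: 6 4-bromo-2-({(2S)-1-[4-(benzyloxy)-3-methoxyphenyl]-3-(benzyloxy)propan-2-yl}oxy)benzaldehyde
Product: 8 4-bromo-2-({(2S)-1-[4-(benzyloxy)-3-methoxyphenyl]-3-(benzyloxy)propan-2-yl}oxy)phenol, via 4-bromo-2-({(2S)-1-[4-(benzyloxy)-3-methoxyphenyl]-3-(benzyloxy)propan-2-yl}oxy)phenyl formate 7 (not isolated)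
Conditions: mCPBA, NaHCO3, CH2Cl2, rt; then K2CO3 (cat.), MeOH, rt
Reagents that add atoms: mCPBA, O=C(OO)c1cccc(Cl)c1
Why: Baeyer–Villiger (Dakin-type) oxidation, in which the o-alkoxyaryl group migrates in the Criegee intermediate, should give the aryl formate, whose methanolysis unmasks the phenol para to bromine without touching the stereocentre.

Step 4
Reactants: 8 4-bromo-2-({(2S)-1-[4-(benzyloxy)-3-methoxyphenyl]-3-(benzyloxy)propan-2-yl}oxy)phenol
Product: 10 (2R,3R)-6-bromo-2-[4-(benzyloxy)-3-methoxyphenyl]-3-[(benzyloxy)methyl]-2,3-dihydro-1,4-benzodioxine, via O-benzyl p-quinone-methide oxocarbenium ion (benzylic cation, DDQH– ion pair) 9 (not isolated)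
Conditions: DDQ (1.05 equiv), 4 Å MS, CH2Cl2, 0 °C to rt; then TFA (cat.), rt
Reagents that add atoms: none
Why: DDQ should form a charge-transfer complex with the 4-benzyloxy-3-methoxyphenyl ring and abstract hydride from its benzylic CH2, giving the para-oxygen-stabilised cation 9; the closest known reaction type is the DDQ-mediated dehydrogenative cyclisation of 2-(3-arylpropyl)phenols to flavans (oxidative benzylic C–H etherification through quinone-methide-type cations). The free phenol then adds to the cationic carbon in a 6-exo-trig closure (the C=C(aryl) bond of 9 is exocyclic to the new ring), forming the O1–C2 bond of the benzodioxane. The new C2 stereocentre is controlled by the existing C3 centre: allylic 1,3-strain holds the C3–H bond in the plane of the cation, the tethered phenol attacks from the face on which its own ether oxygen sits, and H2 and H3 end up anti, which is the trans-(2R,3R) ring with aryl and CH2OBn both equatorial. The trans isomer is also the thermodynamic one, so reversible ionisation of the p-alkoxybenzyl aryl ether under the acid additive should convert any cis material. The step needs oxidation at the dialkoxybenzylic CH2 and not at the phenol, the benzyl ethers or the product; this is secured by that ring being the most electron-rich site, by bromine lowering the oxidisability of the phenol, and by one equivalent of DDQ at low temperature. Loss of H3 to an enol ether is disfavoured because that C–H bond lies in the nodal plane of the cation.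

Step 5
Reactants: 10 (2R,3R)-6-bromo-2-[4-(benzyloxy)-3-methoxyphenyl]-3-[(benzyloxy)methyl]-2,3-dihydro-1,4-benzodioxine
Product: 13 {(2R,3R)-2-[4-(benzyloxy)-3-methoxyphenyl]-3-[(benzyloxy)methyl]-2,3-dihydro-1,4-benzodioxin-6-yl}boronic acid, via {(2R,3R)-2-[4-(benzyloxy)-3-methoxyphenyl]-3-[(benzyloxy)methyl]-2,3-dihydro-1,4-benzodioxin-6-yl}lithium 11 (not isolated), via lithium {(2R,3R)-2-[4-(benzyloxy)-3-methoxyphenyl]-3-[(benzyloxy)methyl]-2,3-dihydro-1,4-benzodioxin-6-yl}tri(propan-2-yloxy)borate 12 (not isolated)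
Conditions: n-BuLi, THF, −78 °C; B(OiPr)3, −78 °C to rt; 1 M HCl
Reagents that add atoms: triisopropyl borate, CC(C)OB(OC(C)C)OC(C)C; water, O
Why: Bromine–lithium exchange at −78 °C should outrun any deprotonation, and trapping of the aryllithium by the borate followed by hydrolysis of the ate complex should give the boronic acid with both stereocentres untouched (lithiation–borylation).

Step 6
Reactants: 14 5,7-dihydroxy-4H-chromen-4-one
Product: 15 5,7-bis(benzyloxy)-4H-chromen-4-one
Conditions: BnBr, K2CO3, DMF, 70 °C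
Reagents that add atoms: benzyl bromide, BrCc1ccccc1
Why: Williamson etherification should benzylate both phenols, the hydrogen-bonded 5-OH reacting on heating, so that the acceptor carries no acidic group into the conjugate addition.

Step 7
Reactants: 13 {(2R,3R)-2-[4-(benzyloxy)-3-methoxyphenyl]-3-[(benzyloxy)methyl]-2,3-dihydro-1,4-benzodioxin-6-yl}boronic acid; 15 5,7-bis(benzyloxy)-4H-chromen-4-one
Product: 16 (2S)-5,7-bis(benzyloxy)-2-{(2R,3R)-2-[4-(benzyloxy)-3-methoxyphenyl]-3-[(benzyloxy)methyl]-2,3-dihydro-1,4-benzodioxin-6-yl}-2,3-dihydro-4H-chromen-4-one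
Conditions: [RhCl(C2H4)2]2 (2.5 mol %), (S)-MeO-F12-BIPHEP (6 mol %), aq. KOH (10 mol %), toluene/H2O, 30 °C; 15 in excess (2 equiv)
Reagents that add atoms: none
Why: Hayashi–Miyaura Rh-catalysed asymmetric 1,4-addition (transmetalation to aryl–Rh, enantiofacial carbometalation of the chromone C2=C3 bond, protonolysis of the oxa-π-allyl rhodium) should form the C2–aryl bond and set the flavanone C2 centre as S under ligand control, the remote benzodioxane centres playing no part; the non-polar medium with little base should suppress retro-oxa-Michael opening and 1,2-addition.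

Step 8
Reactants: 16 (2S)-5,7-bis(benzyloxy)-2-{(2R,3R)-2-[4-(benzyloxy)-3-methoxyphenyl]-3-[(benzyloxy)methyl]-2,3-dihydro-1,4-benzodioxin-6-yl}-2,3-dihydro-4H-chromen-4-one
Product: 17 silandrin, (2S)-5,7-dihydroxy-2-[(2R,3R)-2-(4-hydroxy-3-methoxyphenyl)-3-(hydroxymethyl)-2,3-dihydro-1,4-benzodioxin-6-yl]-2,3-dihydro-4H-chromen-4-one
Conditions: H2 (1 atm), Pd(OH)2/C, THF/MeOH, rt
Reagents that add atoms: none
Why: Catalytic hydrogenolysis should cleave the four O-benzyl groups, while the ring-bound secondary benzylic C–O bonds of the benzodioxane and flavanone react far more slowly and the neutral conditions leave the base-sensitive flavanone C2 centre and the chelated ketone intact.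

**Compound list**

1 | 1-(benzyloxy)-4-bromo-2-methoxybenzene | COc1cc(Br)ccc1OCc1ccccc1 | starting material
2 | (R)-benzyl glycidyl ether, (2R)-2-[(benzyloxy)methyl]oxirane | c1ccccc1COC[C@H]1CO1 | starting material
3 | [4-(benzyloxy)-3-methoxyphenyl]magnesium bromide | COc1cc([Mg]Br)ccc1OCc1ccccc1 | intermediate (not isolated)
4 | (2R)-1-[4-(benzyloxy)-3-methoxyphenyl]-3-(benzyloxy)propan-2-ol | O[C@H](Cc1ccc(OCc2ccccc2)c(OC)c1)COCc1ccccc1 | intermediate
5 | 4-bromo-2-hydroxybenzaldehyde | O=Cc1ccc(Br)cc1O | starting material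
6 | 4-bromo-2-({(2S)-1-[4-(benzyloxy)-3-methoxyphenyl]-3-(benzyloxy)propan-2-yl}oxy)benzaldehyde | O=Cc1ccc(Br)cc1O[C@@H](Cc1ccc(OCc2ccccc2)c(OC)c1)COCc1ccccc1 | intermediate
7 | 4-bromo-2-({(2S)-1-[4-(benzyloxy)-3-methoxyphenyl]-3-(benzyloxy)propan-2-yl}oxy)phenyl formate | O=COc1ccc(Br)cc1O[C@@H](Cc1ccc(OCc2ccccc2)c(OC)c1)COCc1ccccc1 | intermediate (not isolated)
8 | 4-bromo-2-({(2S)-1-[4-(benzyloxy)-3-methoxyphenyl]-3-(benzyloxy)propan-2-yl}oxy)phenol | Oc1ccc(Br)cc1O[C@@H](Cc1ccc(OCc2ccccc2)c(OC)c1)COCc1ccccc1 | intermediate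
9 | O-benzyl p-quinone-methide oxocarbenium ion derived from 8 (benzylic cation, (S) at the aryloxy carbon, DDQH– ion pair) | COC1=CC(=C[C@@H](COCc2ccccc2)Oc2cc(Br)ccc2O)C=CC1=[O+]Cc1ccccc1 | intermediate (not isolated)
10 | (2R,3R)-6-bromo-2-[4-(benzyloxy)-3-methoxyphenyl]-3-[(benzyloxy)methyl]-2,3-dihydro-1,4-benzodioxine | COc1cc([C@H]2Oc3ccc(Br)cc3O[C@@H]2COCc2ccccc2)ccc1OCc1ccccc1 | intermediate
11 | {(2R,3R)-2-[4-(benzyloxy)-3-methoxyphenyl]-3-[(benzyloxy)methyl]-2,3-dihydro-1,4-benzodioxin-6-yl}lithium | COc1cc([C@H]2Oc3ccc([Li])cc3O[C@@H]2COCc2ccccc2)ccc1OCc1ccccc1 | intermediate (not isolated)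
12 | lithium {(2R,3R)-2-[4-(benzyloxy)-3-methoxyphenyl]-3-[(benzyloxy)methyl]-2,3-dihydro-1,4-benzodioxin-6-yl}tri(propan-2-yloxy)borate | COc1cc([C@H]2Oc3ccc([B-](OC(C)C)(OC(C)C)OC(C)C)cc3O[C@@H]2COCc2ccccc2)ccc1OCc1ccccc1.[Li+] | intermediate (not isolated)
13 | {(2R,3R)-2-[4-(benzyloxy)-3-methoxyphenyl]-3-[(benzyloxy)methyl]-2,3-dihydro-1,4-benzodioxin-6-yl}boronic acid | COc1cc([C@H]2Oc3ccc(B(O)O)cc3O[C@@H]2COCc2ccccc2)ccc1OCc1ccccc1 | intermediate
14 | 5,7-dihydroxy-4H-chromen-4-one | O=c1ccoc2cc(O)cc(O)c12 | starting material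
15 | 5,7-bis(benzyloxy)-4H-chromen-4-one | O=c1ccoc2cc(OCc3ccccc3)cc(OCc3ccccc3)c12 | intermediate
16 | (2S)-5,7-bis(benzyloxy)-2-{(2R,3R)-2-[4-(benzyloxy)-3-methoxyphenyl]-3-[(benzyloxy)methyl]-2,3-dihydro-1,4-benzodioxin-6-yl}-2,3-dihydro-4H-chromen-4-one | COc1cc([C@H]2Oc3ccc([C@@H]4CC(=O)c5c(OCc6ccccc6)cc(OCc6ccccc6)cc5O4)cc3O[C@@H]2COCc2ccccc2)ccc1OCc1ccccc1 | intermediate
17 | silandrin, (2S)-5,7-dihydroxy-2-[(2R,3R)-2-(4-hydroxy-3-methoxyphenyl)-3-(hydroxymethyl)-2,3-dihydro-1,4-benzodioxin-6-yl]-2,3-dihydro-4H-chromen-4-one | COc1cc([C@H]2Oc3ccc([C@@H]4CC(=O)c5c(O)cc(O)cc5O4)cc3O[C@@H]2CO)ccc1O | target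

**Step count.** Total: 8 steps. Longest linear sequence: 7 steps (steps 1–5, 7 and 8; step 6 prepares the chromone partner).

**Steps most likely to fail**

1. Step 4 (key step). The free phenol may be oxidised in competition with the benzylic CH2, the cyclised benzylic ether may be oxidised further, the cation may lose a proton to an enol ether, or facial selectivity may be poor. The fallback separates oxidation from ring closure and closes the ring by acid-mediated SN1 etherification under thermodynamic control. It sets out from 6, where the phenol is still masked as the aldehyde and forcing conditions are tolerated. DDQ in AcOH (60 °C) should give the benzylic acetate (1RS,2R)-1-[4-(benzyloxy)-3-methoxyphenyl]-3-(benzyloxy)-2-(5-bromo-2-formylphenoxy)propyl acetate F1. Dakin oxidation (mCPBA, then K2CO3/MeOH, which cleaves formate and acetate together) should give (1RS,2R)-1-[4-(benzyloxy)-3-methoxyphenyl]-3-(benzyloxy)-2-(5-bromo-2-hydroxyphenoxy)propan-1-ol F2. Catalytic BF3·OEt2 or TsOH in CH2Cl2 should then ionise the benzylic alcohol and close the ring to the trans isomer, whatever the configuration at C1. The fallback comes back to the route at 10.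

2. Step 7. Carbometalation of the electron-rich 5,7-dialkoxychromone may be slow, so that protodeboronation consumes the valuable boronic acid, and the enantiomeric purity at C2 may erode through retro-oxa-Michael opening. The fallback abandons the C2–aryl disconnection for the classical chalcone closure and sets out from 10. Lithiation (n-BuLi, THF, −78 °C) and formylation with DMF should give (2R,3R)-2-[4-(benzyloxy)-3-methoxyphenyl]-3-[(benzyloxy)methyl]-2,3-dihydro-1,4-benzodioxine-6-carbaldehyde F3. Claisen–Schmidt condensation with commercial 1-[2,4-bis(benzyloxy)-6-hydroxyphenyl]ethanone (KOH, EtOH/THF) should give the chalcone (E)-1-[2,4-bis(benzyloxy)-6-hydroxyphenyl]-3-{(2R,3R)-2-[4-(benzyloxy)-3-methoxyphenyl]-3-[(benzyloxy)methyl]-2,3-dihydro-1,4-benzodioxin-6-yl}prop-2-en-1-one F4. Oxa-Michael cyclisation (NaOAc, EtOH, reflux) should give 16 together with its C2 epimer, (2R)-5,7-bis(benzyloxy)-2-{(2R,3R)-2-[4-(benzyloxy)-3-methoxyphenyl]-3-[(benzyloxy)methyl]-2,3-dihydro-1,4-benzodioxin-6-yl}-2,3-dihydro-4H-chromen-4-one F5. The two diastereomers are to be separated by preparative HPLC and the epimer recycled by base-mediated ring opening and re-closure. The fallback comes back to the route at 16.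

3. Step 2. The activated homobenzylic alcohol may eliminate to the conjugated cinnamyl ether, or the hindered secondary centre may react sluggishly or with incomplete inversion. The fallback forms the aryl ether by SNAr with retention and sets out from the Grignard reagent 3. Cu-catalysed opening of commercial (S)-benzyl glycidyl ether should give the enantiomeric alcohol (2S)-1-[4-(benzyloxy)-3-methoxyphenyl]-3-(benzyloxy)propan-2-ol F6. Its sodium alkoxide (NaH, DMF, 0 °C to rt) should displace fluoride from commercial 4-bromo-2-fluorobenzaldehyde, activated by the ortho formyl group, without touching the C–O bond of the stereocentre. The fallback comes back to the route at 6.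

**Further compounds**

F1 | step 4 | (1RS,2R)-1-[4-(benzyloxy)-3-methoxyphenyl]-3-(benzyloxy)-2-(5-bromo-2-formylphenoxy)propyl acetate | O=Cc1ccc(Br)cc1O[C@@H](C(OC(C)=O)c1ccc(OCc2ccccc2)c(OC)c1)COCc1ccccc1
F2 | step 4 | (1RS,2R)-1-[4-(benzyloxy)-3-methoxyphenyl]-3-(benzyloxy)-2-(5-bromo-2-hydroxyphenoxy)propan-1-ol | Oc1ccc(Br)cc1O[C@@H](C(O)c1ccc(OCc2ccccc2)c(OC)c1)COCc1ccccc1
F3 | step 7 | (2R,3R)-2-[4-(benzyloxy)-3-methoxyphenyl]-3-[(benzyloxy)methyl]-2,3-dihydro-1,4-benzodioxine-6-carbaldehyde | COc1cc([C@H]2Oc3ccc(C=O)cc3O[C@@H]2COCc2ccccc2)ccc1OCc1ccccc1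
F4 | step 7 | (E)-1-[2,4-bis(benzyloxy)-6-hydroxyphenyl]-3-{(2R,3R)-2-[4-(benzyloxy)-3-methoxyphenyl]-3-[(benzyloxy)methyl]-2,3-dihydro-1,4-benzodioxin-6-yl}prop-2-en-1-one | COc1cc([C@H]2Oc3ccc(/C=C/C(=O)c4c(O)cc(OCc5ccccc5)cc4OCc4ccccc4)cc3O[C@@H]2COCc2ccccc2)ccc1OCc1ccccc1
F5 | step 7 | (2R)-5,7-bis(benzyloxy)-2-{(2R,3R)-2-[4-(benzyloxy)-3-methoxyphenyl]-3-[(benzyloxy)methyl]-2,3-dihydro-1,4-benzodioxin-6-yl}-2,3-dihydro-4H-chromen-4-one | COc1cc([C@H]2Oc3ccc([C@H]4CC(=O)c5c(OCc6ccccc6)cc(OCc6ccccc6)cc5O4)cc3O[C@@H]2COCc2ccccc2)ccc1OCc1ccccc1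
F6 | step 2 | (2S)-1-[4-(benzyloxy)-3-methoxyphenyl]-3-(benzyloxy)propan-2-ol | O[C@@H](Cc1ccc(OCc2ccccc2)c(OC)c1)COCc1ccccc1
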